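## Analysis of the target

The target is a 7-methoxycoumarin, benzene ring A fused to the α-pyranone ring B (O1, C2=O, C3=C4), which carries a four-carbon chain on C6 next to the methoxy group on C7. Along that chain C1' is a benzylic secondary carbinol, C2' bears the (2R)-2-methylbutanoate and C3' is a tertiary carbinol with two methyl groups, so three oxygenated carbons stand in a row. C1' and C2' are both R and, with the chain drawn in zigzag, their oxygens lie on opposite sides, which makes the unit an anti (erythro) 1,2-diol; the third stereocentre is the remote α-carbon of the acyl group and is best bought with the acid. The lactone of ring B is opened by hydroxide or alkoxide and attacked by hard carbon nucleophiles, and its C3=C4 bond is a Michael acceptor that is also reducible. The ester is flanked by two free hydroxyls and can migrate under base, its α-centre can epimerise, and the benzylic C1'–O bond, ortho to the methoxy group and para to O1, can ionise in strong acid. The difficulty is twofold: two adjacent carbinol centres must be set anti and in the right absolute sense on a chain whose only handle is the arene, and three hydroxyls must be told apart so that the acyl group ends on the most hindered secondary one. The plan rests on reading C1'(OH)–C2'(O)–C3' as an aldol retron, in which C1' comes from a formyl group on C6 of ring A, C2' and C3' come from an α-hydroxy methyl ketone, and C3' is completed by a single methyl addition.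

## Retrosynthetic reasoning

Ester and silyl ether (14 → 13 → 11 + 12). The target 14 is traced back to its C1' silyl ether 13, because a free C1' hydroxyl would compete in the acylation. Cutting the acyl–O bond of 13 gives diol 11 and the enantiopure acid 12. The forward esterification must reach a secondary hydroxyl next to a fully substituted carbon while the tertiary hydroxyl stays free. Attaching an enantiopure acid at this point also turns any residual enantiomer of the side chain into a separable diastereomer.

C1' silyl ether (11 → 10). Removing the silyl group leads to triol 10. The forward step must distinguish the benzylic C1' hydroxyl from the C2' hydroxyl, which is shielded by the neighbouring quaternary carbinol carbon. This is steric discrimination and costs no extra handle.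

C3'–CH3 bond (10 → 9 → 8). Cutting one methyl group from C3' turns the tertiary carbinol into a methyl ketone. In the forward direction a methyl nucleophile must add to the ketone and leave the lactone of ring B alone. The two secondary hydroxyls are therefore tied up as the isopropylidene acetal in 8 and 9, so that little more than one equivalent of a weakly basic organometallic is needed. The acetal is hydrolysed between 9 and 10.

C1'–C2' bond, the key disconnection (8 → 7 → 5 + 6). After removal of the acetal, diol ketone 7 is cut between its two carbinol carbons into aldehyde 5 and hydroxyacetone 6. This is the only cut that removes both stereocentres at once and leaves two achiral pieces. A cut at C6–C1' or C2'–C3' would leave a stereocentre in a fragment that then has to be made separately. The forward reaction must join the pieces at the hydroxylated carbon of 6 and set the relative and absolute configuration under catalyst control.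

Formyl group and ring B (5 → 4 → 2 → 1). The formyl C–C bond of 5 is cut to give bromide 4, to be carbonylated. Ring B of 4 is opened at O1–C2 and C3=C4 through cinnamate 3 to salicylaldehyde 2. The C–Br bond of 2 leads to the commercial aldehyde 1. The bromine is placed where the directing effects of hydroxyl, methoxy and formyl converge. The pyranone is built before the second formyl group exists, so only one aldehyde is present in the olefination.

## Alternatives that were turned down

Alternative 1: The two C–O bonds of an oxirane spanning C2' and C3' are disconnected. This leads back to the racemic allylic alcohol 6-(1-hydroxy-3-methylbut-2-en-1-yl)-7-methoxy-2H-chromen-2-one A2 that is itself made from aldehyde 5 and a 2-methylprop-1-enyl metal.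
- Forward key step: a kinetic resolution with the catalyst from Ti(OiPr)4 and D-(−)-diisopropyl tartrate and with tert-butyl hydroperoxide as oxidant. It should consume the (S)-enantiomer of A2 and convert it into the erythro epoxy alcohol 6-[(R)-[(2R)-3,3-dimethyloxiran-2-yl](hydroxy)methyl]-7-methoxy-2H-chromen-2-one A1 and leave the (R)-enantiomer of A2 behind. The carbinol descriptor changes from S to R only because the priorities change. Hydrolytic opening of A1 at C3' would then give triol 10.
- For: the erythro preference of the Ti(OiPr)4/tartrate catalyst gives the anti relationship directly, enantiomeric purity is usually very high, and the C3' oxygen arrives without a methyl addition next to the lactone. On predictability of optical purity it is stronger than the chosen aldol.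
- Against: half of a coupled intermediate is discarded. The alkene of A2 carries a methyl group cis to the carbinol carbon, and this 1,3-allylic strain is the known weak point of the resolution. The benzylic allylic alcohol A2 and the benzylic epoxy alcohol A1 are exposed to Lewis acidic Ti(OiPr)4. The three hydroxyls still have to be told apart afterwards.
- Comparison: the chosen route sets both centres in one catalytic C–C bond formation from achiral materials without a resolution; the resolution is kept as a reserve.

Alternative 2: Ring B is disconnected at O1–C2 and C3=C4. This leads to the salicylaldehyde (1R,2R)-1-[(tert-butyldimethylsilyl)oxy]-1-(5-formyl-4-hydroxy-2-methoxyphenyl)-3-hydroxy-3-methylbutan-2-yl (2R)-2-methylbutanoate A4 in which the complete side chain is already in place.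
- Forward key step: (triphenylphosphoranylidene)ketene would acylate the phenol of A4 and the ester ylide so formed would close ring B by intramolecular Wittig reaction with the ortho formyl group. The product would be (1R,2R)-1-[(tert-butyldimethylsilyl)oxy]-3-hydroxy-1-(7-methoxy-2-oxo-2H-chromen-6-yl)-3-methylbutan-2-yl (2R)-2-methylbutanoate A3 and this compound A3 is the same silyl ether that the chosen route reaches as 13.
- For: no lactone and no Michael acceptor is present while the side chain is built, so the methyl addition and any basic step have no competing electrophile. On chemoselectivity it is stronger than the chosen route.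
- Against: the disconnection says nothing about the two carbinol centres, so the stereochemical problem is only moved onto a benzene ring that must carry a masked phenol and a masked aldehyde through every step on the way to A4 . These must then be unmasked next to an ester and a silyl ether. The ketene ylide can also acylate the free tertiary hydroxyl of A4 . The ring closure to A3 is run on the most valuable material of the synthesis.
- Comparison: the chosen route builds ring B in step 2 from an inexpensive aldehyde and accepts one chemoselective organometallic step in return.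

Alternative 3: The C2'–C3' bond is disconnected. This leads to (2R)-2-[(tert-butyldimethylsilyl)oxy]-2-(7-methoxy-2-oxo-2H-chromen-6-yl)acetaldehyde A6 and an isopropenyl metal.
- Forward key step: the organochromium species from 2-bromopropene, CrCl2 and catalytic NiCl2 would add to A6 under Felkin–Anh control. The product would be 6-[(1R,2S)-1-[(tert-butyldimethylsilyl)oxy]-2-hydroxy-3-methylbut-3-en-1-yl]-7-methoxy-2H-chromen-2-one A5 in which C2' has the spatial arrangement of the target.
- For: the organochromium species generated with CrCl2 leaves the lactone alone. C1' is silylated before the C2' hydroxyl exists, so the hydroxyls of A5 are differentiated by construction. On that point it is stronger than the chosen route, which needs a regioselective silylation.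
- Against: A6 is a doubly activated α-aryl α-silyloxy aldehyde and should racemise easily through its enol. 1,2-Induction from one silyloxy stereocentre is usually moderate. C1' has to be set beforehand by a separate asymmetric step. The isopropenyl group of A5 must later be hydrated in the Markovnikov sense in the presence of the C3=C4 bond and the ester.
- Comparison: the chosen route creates both centres together under catalyst control and brings C3' in at the ketone oxidation level, one methyl addition from the target.

Key step: step 4

Assumption: the target is taken exactly as the SMILES reads, i.e. the (1'R,2'R) anti diol acylated on C2' by (2R)-2-methylbutanoic acid, and this acid is taken as purchasable in enantiopure form.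

## Route

Step 1
Reactants: 1 2-hydroxy-4-methoxybenzaldehyde
Product: 2 5-bromo-2-hydroxy-4-methoxybenzaldehyde
Conditions: Br2 (1.05 equiv), AcOH, rt
Reagents that add atoms: bromine, BrBr
Why: Electrophilic aromatic bromination; C5 is para to the hydroxyl, ortho to the methoxy group and meta to the formyl group, while the other activated position C3 is flanked by two substituents, so substitution at C5 is expected.

Step 2
Reactants: 2 5-bromo-2-hydroxy-4-methoxybenzaldehyde
Product: 4 6-bromo-7-methoxy-2H-chromen-2-one, via ethyl (E)-3-(5-bromo-2-hydroxy-4-methoxyphenyl)prop-2-enoate 3 (not isolated)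
Conditions: Ph3P=CHCO2Et (1.2 equiv), PhNEt2, reflux (ca. 215 °C)
Reagents that add atoms: ethyl (triphenylphosphoranylidene)acetate, CCOC(=O)C=P(c1ccccc1)(c1ccccc1)c1ccccc1
Why: Wittig olefination with a stabilised ylide gives cinnamate 3, which at this temperature isomerises about the double bond and lactonises with loss of ethanol; this is the established one-pot coumarin synthesis from salicylaldehydes, and the aryl bromide is inert to it.

Step 3
Reactants: 4 6-bromo-7-methoxy-2H-chromen-2-one
Product: 5 7-methoxy-2-oxo-2H-chromene-6-carbaldehyde
Conditions: Pd(OAc)2 (3 mol%), Ph2P(CH2)3PPh2 (4 mol%), CO (3 bar), Et3SiH (2 equiv), Na2CO3, DMF, 90 °C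
Reagents that add atoms: carbon monoxide, [C-]#[O+]
Why: Palladium-catalysed reductive carbonylation of an aryl bromide: zerovalent palladium inserts into the C–Br bond, CO inserts to an acylpalladium bromide and the silane delivers hydride to release the aldehyde; no organolithium or Grignard reagent is involved, so the lactone should survive.

Step 4
Reactants: 5 7-methoxy-2-oxo-2H-chromene-6-carbaldehyde; 6 hydroxyacetone
Product: 7 (3R,4R)-3,4-dihydroxy-4-(7-methoxy-2-oxo-2H-chromen-6-yl)butan-2-one
Conditions: D-proline (30 mol%), 6 (10 equiv), DMSO, rt
Reagents that add atoms: none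
Why: D-Proline condenses with 6 to an iminium ion and then to the enamine on the hydroxylated carbon, the more substituted and oxygen-stabilised side, so the C–C bond forms at the carbinol carbon and not at the methyl group. The (E)-enamine adds to the formyl group of 5 through a chair-like, hydrogen-bonded transition state in which the carboxylic acid of the catalyst activates the carbonyl oxygen and the coumarinyl group lies pseudo-equatorial; hydrolysis of the product iminium ion releases 7 and the catalyst. The closest known reaction type is the proline-catalysed direct aldol addition of hydroxyacetone to aldehydes, which gives anti-1,2-diols. No ring is closed. C3 of 7 (C2' of the target) is controlled by the (E)-geometry of the enamine, which places its hydroxyl anti to the new carbinol, and C4 (C1') by the carboxylic acid of the D-catalyst, which steers the enamine to the si face of the aldehyde, so the (3R,4R) isomer is expected. The step needs regioselectivity for the hydroxylated α-carbon, anti diastereoselectivity and enantioselectivity; the aldehyde has no α-hydrogen and cannot enolise or self-condense, the excess of 6 drives the equilibrium, and the metal-free, nearly neutral medium should leave the lactone and its conjugated double bond alone. Aryl aldehydes are the less selective substrate class for this reaction, so some syn diol is anticipated; it is to be removed here or as the trans-dioxolane after step 5, and any residual enantiomer becomes a separable diastereomer once acid 12 is attached in step 9.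

Step 5
Reactants: 7 (3R,4R)-3,4-dihydroxy-4-(7-methoxy-2-oxo-2H-chromen-6-yl)butan-2-one
Product: 8 6-[(4R,5R)-5-acetyl-2,2-dimethyl-1,3-dioxolan-4-yl]-7-methoxy-2H-chromen-2-one
Conditions: Me2C(OMe)2, PPTS (cat.), acetone, rt
Reagents that add atoms: 2,2-dimethoxypropane, COC(C)(C)OC
Why: Acid-catalysed transacetalisation converts the anti diol into its cis-4,5-disubstituted dioxolane without touching either C–O bond at the stereocentres; both hydroxyls are masked for the organometallic step and the acetal of any syn diol is a separable trans-dioxolane.

Step 6
Reactants: 8 6-[(4R,5R)-5-acetyl-2,2-dimethyl-1,3-dioxolan-4-yl]-7-methoxy-2H-chromen-2-one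
Product: 9 6-[(4R,5R)-5-(2-hydroxypropan-2-yl)-2,2-dimethyl-1,3-dioxolan-4-yl]-7-methoxy-2H-chromen-2-one
Conditions: MeMgBr (1.5 equiv), CeCl3 (anhydrous, 1.6 equiv), THF, −78 °C; then aq. NH4Cl
Reagents that add atoms: methylmagnesium bromide, C[Mg]Br
Why: 1,2-Addition of an organocerium reagent: the oxophilic, weakly basic reagent formed from MeMgBr and CeCl3 should add to the ketone much faster than to the conjugated lactone and should not enolise the α-alkoxy ketone, so the cis arrangement on the dioxolane is kept; the new carbinol carbon bears two methyl groups and is not a stereocentre.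

Step 7
Reactants: 9 6-[(4R,5R)-5-(2-hydroxypropan-2-yl)-2,2-dimethyl-1,3-dioxolan-4-yl]-7-methoxy-2H-chromen-2-one
Product: 10 6-[(1R,2R)-1,2,3-trihydroxy-3-methylbutyl]-7-methoxy-2H-chromen-2-one
Conditions: AcOH/H2O (4:1), 45 °C
Reagents that add atoms: none
Why: Acid-catalysed acetal hydrolysis cleaves only the bonds to the isopropylidene carbon, so both stereocentres keep their oxygen; the weak carboxylic acid medium should not ionise the benzylic C–O bond or open the lactone.

Step 8
Reactants: 10 6-[(1R,2R)-1,2,3-trihydroxy-3-methylbutyl]-7-methoxy-2H-chromen-2-one
Product: 11 6-[(1R,2R)-1-[(tert-butyldimethylsilyl)oxy]-2,3-dihydroxy-3-methylbutyl]-7-methoxy-2H-chromen-2-one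
Conditions: TBSCl (1.1 equiv), imidazole, DMF, 0 °C
Reagents that add atoms: tert-butyldimethylsilyl chloride, CC(C)(C)[Si](C)(C)Cl
Why: Sterically controlled silyl ether formation: the tertiary hydroxyl is inert to the silyl chloride and the C2' hydroxyl is neopentylic, next to the quaternary carbinol carbon, so the benzylic C1' hydroxyl should react first.

Step 9
Reactants: 11 6-[(1R,2R)-1-[(tert-butyldimethylsilyl)oxy]-2,3-dihydroxy-3-methylbutyl]-7-methoxy-2H-chromen-2-one; 12 (2R)-2-methylbutanoic acid
Product: 13 (1R,2R)-1-[(tert-butyldimethylsilyl)oxy]-3-hydroxy-1-(7-methoxy-2-oxo-2H-chromen-6-yl)-3-methylbutan-2-yl (2R)-2-methylbutanoate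
Conditions: DCC (2 equiv), DMAP (0.5 equiv), CH2Cl2, 0 °C to rt
Reagents that add atoms: none
Why: Steglich esterification through the acylpyridinium ion; the secondary C2' hydroxyl is expected to be acylated well before the tertiary one, and the neutral carbodiimide activation does not pass through a ketene, so the α-centre of the acid should be retained.

Step 10
Reactants: 13 (1R,2R)-1-[(tert-butyldimethylsilyl)oxy]-3-hydroxy-1-(7-methoxy-2-oxo-2H-chromen-6-yl)-3-methylbutan-2-yl (2R)-2-methylbutanoate
Product: 14 (1R,2R)-1,3-dihydroxy-1-(7-methoxy-2-oxo-2H-chromen-6-yl)-3-methylbutan-2-yl (2R)-2-methylbutanoate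
Conditions: HF·pyridine, pyridine, THF, 0 °C to rt
Reagents that add atoms: none
Why: Fluoride-driven cleavage of the Si–O bond in a buffered, slightly acidic medium, in which no alkoxide is formed next to the ester, so acyl migration to C1' or C3' should be suppressed and the lactone stays closed.

## Compound list

1 | 2-hydroxy-4-methoxybenzaldehyde | COc1ccc(C=O)c(O)c1 | starting material
2 | 5-bromo-2-hydroxy-4-methoxybenzaldehyde | COc1cc(O)c(C=O)cc1Br | intermediate
3 | ethyl (E)-3-(5-bromo-2-hydroxy-4-methoxyphenyl)prop-2-enoate | CCOC(=O)/C=C/c1cc(Br)c(OC)cc1O | intermediate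
4 | 6-bromo-7-methoxy-2H-chromen-2-one | COc1cc2oc(=O)ccc2cc1Br | intermediate
5 | 7-methoxy-2-oxo-2H-chromene-6-carbaldehyde | O=Cc1cc2ccc(=O)oc2cc1OC | intermediate
6 | hydroxyacetone | CC(=O)CO | starting material
7 | (3R,4R)-3,4-dihydroxy-4-(7-methoxy-2-oxo-2H-chromen-6-yl)butan-2-one | O[C@H]([C@H](O)c1cc2ccc(=O)oc2cc1OC)C(C)=O | intermediate
8 | 6-[(4R,5R)-5-acetyl-2,2-dimethyl-1,3-dioxolan-4-yl]-7-methoxy-2H-chromen-2-one | CC1(C)O[C@H]([C@H](O1)c3cc4ccc(=O)oc4cc3OC)C(C)=O | intermediate
9 | 6-[(4R,5R)-5-(2-hydroxypropan-2-yl)-2,2-dimethyl-1,3-dioxolan-4-yl]-7-methoxy-2H-chromen-2-one | CC1(C)O[C@H]([C@H](O1)c3cc4ccc(=O)oc4cc3OC)C(C)(C)O | intermediate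
10 | 6-[(1R,2R)-1,2,3-trihydroxy-3-methylbutyl]-7-methoxy-2H-chromen-2-one | O[C@H]([C@H](O)c1cc2ccc(=O)oc2cc1OC)C(C)(C)O | intermediate
11 | 6-[(1R,2R)-1-[(tert-butyldimethylsilyl)oxy]-2,3-dihydroxy-3-methylbutyl]-7-methoxy-2H-chromen-2-one | O[C@H]([C@H](O[Si](C)(C)C(C)(C)C)c1cc2ccc(=O)oc2cc1OC)C(C)(C)O | intermediate
12 | (2R)-2-methylbutanoic acid | CC[C@@H](C)C(=O)O | starting material
13 | (1R,2R)-1-[(tert-butyldimethylsilyl)oxy]-3-hydroxy-1-(7-methoxy-2-oxo-2H-chromen-6-yl)-3-methylbutan-2-yl (2R)-2-methylbutanoate | CC[C@@H](C)C(=O)O[C@H]([C@H](O[Si](C)(C)C(C)(C)C)c1cc2ccc(=O)oc2cc1OC)C(C)(C)O | intermediate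
14 | (1R,2R)-1,3-dihydroxy-1-(7-methoxy-2-oxo-2H-chromen-6-yl)-3-methylbutan-2-yl (2R)-2-methylbutanoate | CC[C@@H](C)C(=O)O[C@H]([C@H](O)c1cc2ccc(=O)oc2cc1OC)C(C)(C)O | target

## Step count and least certain steps

Total step count: 10. Longest linear sequence: 10 steps, from 1 to 14; 6 and 12 are bought and enter at steps 4 and 9.

Step 4 (key step). The formyl group of 5 is deactivated by the ortho methoxy group and the para ring oxygen, so the addition may be slow and may revert by retro-aldol reaction. An aryl group gains less from the pseudo-equatorial position than a branched alkyl group, so discrimination between anti and syn approach and between the two faces may be incomplete. The fallback sets out from 5 and comes back to the route at 10, so that steps 4 to 7 are passed over. Nozaki–Hiyama–Kishi addition of 1-bromo-2-methylprop-1-ene (CrCl2, catalytic NiCl2, DMF) to 5, which spares the lactone, would give racemic 6-(1-hydroxy-3-methylbut-2-en-1-yl)-7-methoxy-2H-chromen-2-one F1, the compound called A2 above. A Sharpless kinetic resolution (Ti(OiPr)4, D-(−)-diisopropyl tartrate, tert-butyl hydroperoxide, 4 Å molecular sieves, CH2Cl2, −20 °C) would then convert the (S)-enantiomer into the erythro epoxy alcohol 6-[(R)-[(2R)-3,3-dimethyloxiran-2-yl](hydroxy)methyl]-7-methoxy-2H-chromen-2-one F2, identical with A1, and the unreacted enantiomer is separated. Dilute HClO4 in THF/H2O at 0 °C would open the oxirane at the tertiary carbon C3' with the C2'–O bond intact and give triol 10.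

Step 6. The methyl nucleophile may attack the lactone carbonyl or C4 of ring B. Deprotonation at the dioxolane carbon next to the ketone would turn the cis-dioxolane into the more stable trans isomer. The fallback sets out from 8 and comes back to the route at 9. Takai–Lombardo methylenation (CH2Br2, Zn, TiCl4, THF), which is not basic and spares esters, would give 6-[(4R,5S)-2,2-dimethyl-5-(prop-1-en-2-yl)-1,3-dioxolan-4-yl]-7-methoxy-2H-chromen-2-one F3. Markovnikov hydration by oxymercuration and demercuration would then give 9 (Hg(OAc)2, THF/H2O; then NaBH4, aq. NaOH, 0 °C, followed by mild acidification to re-close any opened lactone). It is selective for the electron-rich 1,1-disubstituted alkene over the conjugated C3=C4 bond.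

Step 8. Silylation may also take place at the C2' hydroxyl or twice, because the ortho methoxy group crowds the benzylic hydroxyl as well. The fallback sets out from 9 and comes back to the route at 11, replacing steps 7 and 8. Equilibration of 9 with catalytic TsOH in dry acetone should move the isopropylidene group from the crowded cis-1',2' position to the 2',3' diol. The product is 6-[(R)-hydroxy[(4R)-2,2,5,5-tetramethyl-1,3-dioxolan-4-yl]methyl]-7-methoxy-2H-chromen-2-one F4, in which the benzylic hydroxyl is the only free one. TBSCl and imidazole in DMF would give 6-[(R)-[(tert-butyldimethylsilyl)oxy][(4R)-2,2,5,5-tetramethyl-1,3-dioxolan-4-yl]methyl]-7-methoxy-2H-chromen-2-one F5, and 80% aqueous AcOH at rt would hydrolyse the acetal in the presence of the secondary silyl ether and give 11.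

Step 9. Acylation of the neopentylic C2' hydroxyl next to a bulky silyl ether may be slow. Forcing it invites rearrangement of the activated acid to the N-acylurea, acylation of the tertiary hydroxyl and silyl migration from C1' to C2'. The fallback sets out from 10 and ends at the target 14, replacing steps 8 to 10. tBu2Si(OTf)2 and 2,6-lutidine in CH2Cl2 at 0 °C should bridge the 1,3-related C1' and C3' oxygens in a six-membered ring. The product is 6-[(4R,5R)-2,2-di-tert-butyl-5-hydroxy-6,6-dimethyl-1,3,2-dioxasilinan-4-yl]-7-methoxy-2H-chromen-2-one F6, which leaves C2' as the only free hydroxyl. Esterification with 12 (DCC, DMAP, CH2Cl2) would give (4R,5R)-2,2-di-tert-butyl-4-(7-methoxy-2-oxo-2H-chromen-6-yl)-6,6-dimethyl-1,3,2-dioxasilinan-5-yl (2R)-2-methylbutanoate F7, and HF·pyridine in THF would remove the silylene and give 14.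

Step 3. Hydride transfer to the arylpalladium species before CO insertion would remove the bromine without formylation, and a Pd–H intermediate together with the silane may reduce the C3=C4 bond. The fallback sets out from 4 and comes back to the route at 5. Stille coupling with tributyl(vinyl)stannane (Pd(PPh3)4, toluene, 100 °C) would give 6-ethenyl-7-methoxy-2H-chromen-2-one F8. Lemieux–Johnson cleavage (OsO4 catalytic, NaIO4, 2,6-lutidine, dioxane/H2O), which should prefer the electron-rich styrene-type double bond over C3=C4, would give 5.

## Further compounds

F1 | step 4 | 6-(1-hydroxy-3-methylbut-2-en-1-yl)-7-methoxy-2H-chromen-2-one (racemic) | CC(C)=CC(O)c1cc2ccc(=O)oc2cc1OC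
F2 | step 4 | 6-[(R)-[(2R)-3,3-dimethyloxiran-2-yl](hydroxy)methyl]-7-methoxy-2H-chromen-2-one | CC1(C)O[C@@H]1[C@H](O)c2cc3ccc(=O)oc3cc2OC
F3 | step 6 | 6-[(4R,5S)-2,2-dimethyl-5-(prop-1-en-2-yl)-1,3-dioxolan-4-yl]-7-methoxy-2H-chromen-2-one | CC1(C)O[C@H]([C@H](O1)c3cc4ccc(=O)oc4cc3OC)C(C)=C
F4 | step 8 | 6-[(R)-hydroxy[(4R)-2,2,5,5-tetramethyl-1,3-dioxolan-4-yl]methyl]-7-methoxy-2H-chromen-2-one | CC1(C)O[C@H]([C@H](O)c3cc4ccc(=O)oc4cc3OC)C(C)(C)O1
F5 | step 8 | 6-[(R)-[(tert-butyldimethylsilyl)oxy][(4R)-2,2,5,5-tetramethyl-1,3-dioxolan-4-yl]methyl]-7-methoxy-2H-chromen-2-one | CC1(C)O[C@H]([C@H](O[Si](C)(C)C(C)(C)C)c3cc4ccc(=O)oc4cc3OC)C(C)(C)O1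
F6 | step 9 | 6-[(4R,5R)-2,2-di-tert-butyl-5-hydroxy-6,6-dimethyl-1,3,2-dioxasilinan-4-yl]-7-methoxy-2H-chromen-2-one | O[C@H]([C@H](O1)c3cc4ccc(=O)oc4cc3OC)C(C)(C)O[Si]1(C(C)(C)C)C(C)(C)C
F7 | step 9 | (4R,5R)-2,2-di-tert-butyl-4-(7-methoxy-2-oxo-2H-chromen-6-yl)-6,6-dimethyl-1,3,2-dioxasilinan-5-yl (2R)-2-methylbutanoate | CC[C@@H](C)C(=O)O[C@H]([C@H](O1)c3cc4ccc(=O)oc4cc3OC)C(C)(C)O[Si]1(C(C)(C)C)C(C)(C)C
F8 | step 3 | 6-ethenyl-7-methoxy-2H-chromen-2-one | COc1cc2oc(=O)ccc2cc1C=C
A1 | alternative 1 | 6-[(R)-[(2R)-3,3-dimethyloxiran-2-yl](hydroxy)methyl]-7-methoxy-2H-chromen-2-one | CC1(C)O[C@@H]1[C@H](O)c2cc3ccc(=O)oc3cc2OC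
A2 | alternative 1 | 6-(1-hydroxy-3-methylbut-2-en-1-yl)-7-methoxy-2H-chromen-2-one (racemic) | CC(C)=CC(O)c1cc2ccc(=O)oc2cc1OC
A3 | alternative 2 | (1R,2R)-1-[(tert-butyldimethylsilyl)oxy]-3-hydroxy-1-(7-methoxy-2-oxo-2H-chromen-6-yl)-3-methylbutan-2-yl (2R)-2-methylbutanoate | CC[C@@H](C)C(=O)O[C@H]([C@H](O[Si](C)(C)C(C)(C)C)c1cc2ccc(=O)oc2cc1OC)C(C)(C)O
A4 | alternative 2 | (1R,2R)-1-[(tert-butyldimethylsilyl)oxy]-1-(5-formyl-4-hydroxy-2-methoxyphenyl)-3-hydroxy-3-methylbutan-2-yl (2R)-2-methylbutanoate | CC[C@@H](C)C(=O)O[C@H]([C@H](O[Si](C)(C)C(C)(C)C)c1cc(C=O)c(O)cc1OC)C(C)(C)O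
A5 | alternative 3 | 6-[(1R,2S)-1-[(tert-butyldimethylsilyl)oxy]-2-hydroxy-3-methylbut-3-en-1-yl]-7-methoxy-2H-chromen-2-one | O[C@H]([C@H](O[Si](C)(C)C(C)(C)C)c1cc2ccc(=O)oc2cc1OC)C(C)=C
A6 | alternative 3 | (2R)-2-[(tert-butyldimethylsilyl)oxy]-2-(7-methoxy-2-oxo-2H-chromen-6-yl)acetaldehyde | O=C[C@H](O[Si](C)(C)C(C)(C)C)c1cc2ccc(=O)oc2cc1OC
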